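**Plan**

1. Numbering: ring A (oxepane) O1–C2(Me2)–C3(OH)–C4–C5–C6(Me)–C7; ring B C6–C7–C8–C9–C10(Me)(OH)–C11; linker C12–C13; ring C C14–C15(Me)=C16–C17–C18–C23; ring D C18–C19(Me)(OH)–C20–C21–C22(Me2)–C23.
2. Cuts: C12–C13 (Wittig, then reduction) divides the molecule. In the right half C13–C14 is cut, then C18–C19 (acyloin shift, which takes ring D back to a cyclopentane with acetyl and hydroxyl on C20), then C14–C23 and C17–C18 (Diels–Alder). In the left half O1–C2, C6–C11 and C10–O fall in one epoxide cascade back to farnesyl acetate.
3. Enabling feature: in ring D, C19 is a tertiary methyl carbinol bonded to the ring-fusion carbon C18 and flanked by C20. This is what an α-ketol shift leaves when C18 of a 1-acetylcyclopentanol (carbinol carbon C20) migrates to the acetyl carbon, so ring D can be grown from the five-membered ring C18–C20–C21–C22–C23.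
4. Forward order: the five-membered ring is bought; ring C by Diels–Alder; C14 enone; acetyl carbinol at C20; ring D by the shift; C20 deoxygenated and C13 added. Rings A and B are made together from a diepoxide. Union at C12=C13, reduction, desilylation.
5. Stereochemistry: C18 and C23 from the catalyst-controlled cis cycloaddition; C20 from convex-face osmylation, and C19 from it through the chelated shift (C18 migrates with retention); C14 from hydroboration anti to C22; C3, C7 and (by inversion) C6 from Shi epoxidation; C10 and C11 from anti addition to the E-alkene in a chair.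

Key step: step 7

Assumption: the (S)-configured oxazaborolidinium catalyst of step 1 is assumed to leave open the face of enone 1 on which C1, C3 and H around C2 run counterclockwise; if the sense is the reverse, the (R)-catalyst is used and nothing else changes.

**Route**

Step 1
Reactants: 1 4,4-dimethylcyclopent-2-en-1-one; 2 isoprene
Product: 3 cis-hydrindenone (C20 ketone, C15=C16)
Conditions: (S)-3,3-diphenyl-1-(o-tolyl)tetrahydro-1H,3H-pyrrolo[1,2-c][1,3,2]oxazaborole (20 mol%), (CF3SO2)2NH, CH2Cl2, −40 → −20 °C
Reagents that add atoms: none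
Why: Lewis-acid-catalysed Diels–Alder reaction in which the boron-bound enone is attacked on the open face, suprafacial addition makes the C18/C23 ring fusion cis, and the diene methyl ends para to the carbonyl-bearing carbon, i.e. on C15.

Step 2
Reactants: 3 cis-hydrindenone
Product: 4 C14 allylic alcohol
Conditions: SeO2 (0.3 equiv), t-BuOOH, CH2Cl2, rt
Reagents that add atoms: tert-butyl hydroperoxide, CC(C)(C)OO
Why: SeO2 allylic oxidation (ene reaction at C16, then [2,3]-shift) goes to the ring methylene on the more substituted alkene carbon, C14, and leaves C15=C16 in place; the new carbinol centre is removed in step 3.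

Step 3
Reactants: 4 C14 allylic alcohol
Product: 5 enedione (C14 enone, C20 ketone)
Conditions: Dess–Martin periodinane, NaHCO3, CH2Cl2, 0 °C → rt
Reagents that add atoms: none
Why: Dess–Martin oxidation of the allylic alcohol gives the conjugated enone under buffered conditions that do not epimerise the ring-fusion centres.

Step 4
Reactants: 5 enedione; 6 ethyltriphenylphosphonium bromide
Product: 8 C20-ethylidene enone, via ethylidenetriphenylphosphorane 7 (not isolated)
Conditions: KOt-Bu, THF, 0 °C; then 5, 0 °C → rt
Reagents that add atoms: none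
Why: Wittig olefination in which the unstabilised ylide takes the open, saturated cyclopentanone C20 in preference to the conjugated and doubly flanked C14 carbonyl; alkene geometry is of no consequence because C19 becomes a carbonyl in step 6.

Step 5
Reactants: 8 C20-ethylidene enone
Product: 9 C19,C20-diol
Conditions: OsO4 (2 mol%), N-methylmorpholine N-oxide, acetone/H2O, rt
Reagents that add atoms: N-methylmorpholine N-oxide, C[N+]1([O-])CCOCC1; water, O
Why: Catalytic osmylation (Upjohn dihydroxylation) picks the electron-rich ethylidene over the electron-poor enone alkene and comes from the convex face of the cis-hydrindane (the face of H18 and H23), which puts the C20 hydroxyl on that face.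

Step 6
Reactants: 9 C19,C20-diol
Product: 10 α-ketol (1-acetylcyclopentanol in the cis-hydrindane)
Conditions: Dess–Martin periodinane, NaHCO3, CH2Cl2, 0 °C → rt
Reagents that add atoms: none
Why: Dess–Martin oxidation converts only the secondary C19 alcohol, the tertiary C20 carbinol being inert, and so gives the α-ketol.

Step 7
Reactants: 10 α-ketol
Product: 11 ring-expanded ketol (rings C and D, C19 carbinol, C20 ketone)
Conditions: BF3·OEt2 (2.5 equiv), CH2Cl2, −20 → 0 °C
Reagents that add atoms: none
Why: BF3 binds the C20 hydroxyl and the acetyl oxygen in a five-membered chelate (a further equivalent sits on the enone), which holds O–C20–C19–O syn-periplanar with the C20–C18 and C20–C21 bonds on either side of the acetyl plane; C18 then moves with its bonding pair to the carbonyl carbon C19 while C20–O becomes the new carbonyl, a Lewis-acid α-ketol (acyloin) rearrangement of the type used for D-homoannulation of 17-hydroxy-20-keto steroids. Ring D is formed by ring enlargement and not by an end-to-end cyclisation: the five-membered ring C18–C20–C21–C22–C23 takes up C19 through a suprafacial 1,2-shift, and C18 migrates with retention, so the cis ring fusion is carried over. The new stereocentre C19 is set by the C20 carbinol, because with the hydroxyl on the convex face and the acetyl oxygen chelated syn to it C18 reaches only one face of the carbonyl, which leaves the C19 hydroxyl cis to H18 and the methyl trans, as in the target. The step needs C18 and not C21 to migrate: C18 is the more substituted carbon and carries the positive charge of the transition state better, migration of C21 is slowed by its neopentyl position and would place the new quaternary carbinol 1,3 to the gem-dimethyl carbon C22, and since the shift is reversible the less congested ketol should also prevail at equilibrium. The ring C alkene is part of an enone and therefore cannot attack the activated acetyl group in a Prins reaction. Relief of cyclopentane strain on going to the six-membered ring drives the change.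

Step 8
Reactants: 11 ring-expanded ketol
Product: 12 C19 triethylsilyl ether
Conditions: Et3SiOTf, 2,6-lutidine, CH2Cl2, −78 → 0 °C
Reagents that add atoms: triethylsilyl trifluoromethanesulfonate, CC[Si](CC)(CC)OS(=O)(=O)C(F)(F)F
Why: Silyl ether formation with the silyl triflate covers the tertiary carbinol so that it can neither close a cyclic thiocarbonate in step 10 nor quench the ylide later.

Step 9
Reactants: 12 C19 triethylsilyl ether
Product: 13 C20 alcohol
Conditions: NaBH4, MeOH/CH2Cl2, −78 → −40 °C
Reagents that add atoms: none
Why: Chemoselective borohydride reduction takes the saturated, α-oxygenated C20 ketone before the conjugated enone; either C20 epimer serves because the centre is removed in step 11.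

Step 10
Reactants: 13 C20 alcohol
Product: 14 C20 O-phenyl thionocarbonate
Conditions: PhOC(S)Cl, pyridine, DMAP, CH2Cl2, rt
Reagents that add atoms: O-phenyl chlorothionoformate, S=C(Cl)Oc1ccccc1
Why: Acylation of the secondary alcohol (thionocarbonate formation) prepares the radical deoxygenation; the tertiary oxygen is silylated and cannot compete.

Step 11
Reactants: 14 C20 O-phenyl thionocarbonate
Product: 15 enone with C20 methylene
Conditions: Bu3SnH (0.3 M), AIBN, toluene, 90 °C
Reagents that add atoms: none
Why: Barton–McCombie deoxygenation in which the tin radical adds to C=S, the C20–O bond fragments and the secondary radical is reduced; the high tin hydride concentration is chosen so that the radical is trapped before it can add to C16 of the enone.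

Step 12
Reactants: 15 enone with C20 methylene
Product: 16 C14-methylene diene
Conditions: Zn, CH2Br2, TiCl4, THF/CH2Cl2, 0 °C → rt
Reagents that add atoms: dibromomethane, BrCBr
Why: Takai–Lombardo methylenation converts hindered, enolisable ketones without base, so C23 next to the carbonyl keeps its configuration.

Step 13
Reactants: 16 C14-methylene diene
Product: 18 C13 alcohol, via B-alkyl-9-borabicyclononane 17 (not isolated)
Conditions: 9-BBN, THF, 0 °C → rt; then NaOH, H2O2, 0 °C
Reagents that add atoms: hydrogen peroxide, OO
Why: Hydroboration–oxidation in which 9-BBN adds to the terminal methylene with boron on C13 and delivers hydrogen to C14 from the face opposite the C23–C22 bond (held axial by allylic strain with the methylene), which sets C14 with H cis to H23; oxidation goes with retention.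

Step 14
Reactants: 18 C13 alcohol
Product: 19 C13 iodide
Conditions: I2, PPh3, imidazole, CH2Cl2, 0 °C → rt
Reagents that add atoms: iodine, II
Why: Appel-type iodination, an SN2 displacement of the oxyphosphonium group at the primary carbon.

Step 15
Reactants: 19 C13 iodide
Product: 20 C13 triphenylphosphonium iodide
Conditions: PPh3, MeCN, 85 °C (sealed tube)
Reagents that add atoms: triphenylphosphine, c1ccc(cc1)P(c1ccccc1)c1ccccc1
Why: Quaternisation of the phosphine by the primary iodide (SN2) gives the Wittig salt under neutral conditions that the tertiary silyl ether tolerates.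

Step 16
Reactants: 21 (2E,6E)-farnesyl acetate
Product: 22 (6S,7S,10S)-diepoxy farnesyl acetate
Conditions: L-fructose-derived Shi ketone (1,2:4,5-di-O-isopropylidene-β-L-erythro-2,3-hexodiulo-2,6-pyranose, 30 mol%), Oxone (2KHSO5·KHSO4·K2SO4), K2CO3, Bu4NHSO4, MeCN/dimethoxymethane/aq. Na2B4O7 buffer, 0 °C
Reagents that add atoms: potassium peroxymonosulfate, [K+].[O-]S(=O)(=O)OO
Why: Shi epoxidation, in which the chiral dioxirane epoxidises the two electron-rich trisubstituted alkenes through a spiro transition state on the same enantioface of each, while the alkene deactivated by the allylic acetate is left.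

Step 17
Reactants: 22 (6S,7S,10S)-diepoxy farnesyl acetate
Product: 25 bicyclic triol (rings A and B), via dioxanylium triflate 23 (not isolated), via hydroxy acetate 24 (not isolated)
Conditions: Me3SiOTf (1.2 equiv), 2,6-di-tert-butyl-4-methylpyridine, CH2Cl2, −78 °C; aq. NaHCO3; then K2CO3, MeOH, rt
Reagents that add atoms: none
Why: Proposed new method: Me3SiOTf silylates the terminal epoxide oxygen, the oxygen of the C6–C7 epoxide opens it at the tertiary carbon C2 (7-endo, giving the oxepane and a bicyclic epoxonium ion), the C10=C11 alkene opens that ion at tertiary C6 with inversion through a chair (6-endo, ring B), and the acetate carbonyl oxygen captures the developing C10 cation anti to the new C6–C11 bond as a six-membered dioxanylium ion, which water and then methanol take apart to the triol; C3 and C7 keep the epoxide configuration, C6 is inverted, and anti addition across the E-alkene puts the C10 oxygen and C12 equatorial; the closest known reactions are the silyl-triflate-promoted tandem endo-oxacyclisation/carbacyclisation of 1,5-diepoxides that ends at alkenes or enol silanes, and the acetate-assisted termination in the superacid cyclisation of farnesyl acetate to the drimane-8,11-diol monoacetate.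

Step 18
Reactants: 25 bicyclic triol
Product: 26 tris(triethylsilyl) ether
Conditions: Et3SiOTf (4 equiv), 2,6-lutidine, CH2Cl2, −78 → 0 °C
Reagents that add atoms: triethylsilyl trifluoromethanesulfonate, CC[Si](CC)(CC)OS(=O)(=O)C(F)(F)F
Why: Silyl ether formation with the silyl triflate covers the primary, secondary and tertiary hydroxyls alike.

Step 19
Reactants: 26 tris(triethylsilyl) ether
Product: 27 C12 aldehyde
Conditions: (COCl)2, DMSO, CH2Cl2, −78 → −30 °C; then Et3N
Reagents that add atoms: none
Why: Swern oxidation of a primary triethylsilyl ether, in which the chlorosulfonium salt attacks the least hindered silyl ether oxygen, the silyl group leaves as its chloride and the alkoxysulfonium ylide collapses to the aldehyde, the secondary and tertiary silyl ethers being untouched.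

Step 20
Reactants: 20 C13 triphenylphosphonium iodide; 27 C12 aldehyde
Product: 29 C12=C13 Z-alkene, via phosphorus ylide 28 (not isolated)
Conditions: NaN(SiMe3)2, THF, −78 → 0 °C; then 27, −78 °C → rt
Reagents that add atoms: none
Why: Wittig olefination by the unstabilised ylide forms the C12=C13 bond (mainly Z, geometry irrelevant), and the shielded C11–H is not removed, so C11 keeps its equatorial side chain.

Step 21
Reactants: 29 C12=C13 Z-alkene
Product: 30 tris(triethylsilyl) ether of the target
Conditions: 2-nitrobenzenesulfonylhydrazide, Et3N, CH2Cl2, rt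
Reagents that add atoms: none
Why: Diimide reduction adds hydrogen syn to the 1,2-disubstituted C12=C13 bond and is too slow at the hindered trisubstituted C15=C16 bond to touch it.

Step 22
Reactants: 30 tris(triethylsilyl) ether of the target
Product: 31 target
Conditions: HF·pyridine, pyridine, THF, 0 °C → rt
Reagents that add atoms: none
Why: Fluoride-mediated desilylation frees the C3, C10 and C19 hydroxyls under buffered conditions that do not ionise the tertiary carbinols.

**Compound list**

1 | 4,4-dimethylcyclopent-2-en-1-one | CC1(C)CC(=O)C=C1 | starting material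
2 | isoprene (2-methylbuta-1,3-diene) | C=CC(C)=C | starting material
3 | (3aR,7aS)-3,3,5-trimethyl-2,3,3a,4,7,7a-hexahydro-1H-inden-1-one; cis-fused, C20 ketone, C15=C16 | CC1=CC[C@H]2[C@@H](C1)C(C)(C)CC2=O | intermediate
4 | C14 allylic alcohol of 3 (4-hydroxy-3,3,5-trimethyl-2,3,3a,4,7,7a-hexahydro-1H-inden-1-one); cis-fused, hydroxyl on the face of H23, expected major epimer | CC1=CC[C@H]2[C@@H]([C@H]1O)C(C)(C)CC2=O | intermediate
5 | (3aR,7aS)-3,3,5-trimethyl-3,3a,7,7a-tetrahydro-1H-indene-1,4(2H)-dione; cis-fused, C14 enone and C20 ketone | CC1=CC[C@H]2[C@@H](C1=O)C(C)(C)CC2=O | intermediate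
6 | ethyltriphenylphosphonium bromide | CC[P+](c1ccccc1)(c1ccccc1)c1ccccc1.[Br-] | starting material
7 | ethylidenetriphenylphosphorane | CC=P(c1ccccc1)(c1ccccc1)c1ccccc1 | intermediate (not isolated)
8 | 1-ethylidene-3,3,5-trimethyl-1,2,3,3a,7,7a-hexahydro-4H-inden-4-one; cis-fused as 5, C20=C19 drawn E (methyl syn to C21), the Z isomer serves equally | CC1=CC[C@H]2[C@@H](C1=O)C(C)(C)C\C2=C/C | intermediate
9 | 1-hydroxy-1-(1-hydroxyethyl)-3,3,5-trimethyl-1,2,3,3a,7,7a-hexahydro-4H-inden-4-one; cis-fused, C20 hydroxyl on the convex face (cis to H18), C19 carbinol as formed from the E alkene | CC1=CC[C@H]2[C@@H](C1=O)C(C)(C)C[C@@]2(O)[C@H](C)O | intermediate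
10 | 1-acetyl-1-hydroxy-3,3,5-trimethyl-1,2,3,3a,7,7a-hexahydro-4H-inden-4-one; cis-fused, C20 hydroxyl cis to H18 (convex face), acetyl on the concave face | CC1=CC[C@H]2[C@@H](C1=O)C(C)(C)C[C@@]2(O)C(C)=O | intermediate
11 | 5-hydroxy-2,5,8,8-tetramethyl-4a,5,8,8a-tetrahydronaphthalene-1,6(4H,7H)-dione; cis-fused, C19 hydroxyl cis to H18, C19 methyl trans; C14 enone, C20 ketone | CC1=CC[C@H]2[C@@H](C1=O)C(C)(C)CC(=O)[C@]2(C)O | intermediate
12 | C19 triethylsilyl ether of 11 | CC1=CC[C@H]2[C@@H](C1=O)C(C)(C)CC(=O)[C@]2(C)O[Si](CC)(CC)CC | intermediate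
13 | C20 alcohol from 12 (C14 enone kept); C20 epimer drawn arbitrarily, both serve | CC1=CC[C@H]2[C@@H](C1=O)C(C)(C)C[C@@H](O)[C@]2(C)O[Si](CC)(CC)CC | intermediate
14 | C20 O-phenyl thionocarbonate of 13 | CC1=CC[C@H]2[C@@H](C1=O)C(C)(C)C[C@@H](OC(=S)Oc1ccccc1)[C@]2(C)O[Si](CC)(CC)CC | intermediate
15 | 2,5,8,8-tetramethyl-5-(triethylsilyloxy)-4a,5,6,7,8,8a-hexahydronaphthalen-1(4H)-one; cis-fused, C19 as in 11 | CC1=CC[C@H]2[C@@H](C1=O)C(C)(C)CC[C@]2(C)O[Si](CC)(CC)CC | intermediate
16 | C14-methylene diene from 15 (C13H2=C14–C15(Me)=C16) | CC1=CC[C@H]2[C@@H](C1=C)C(C)(C)CC[C@]2(C)O[Si](CC)(CC)CC | intermediate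
17 | B-(C13-alkyl)-9-borabicyclo[3.3.1]nonane; C14–H cis to H23 | CC1=CC[C@H]2[C@@H]([C@@H]1CB1C3CCCC1CCC3)C(C)(C)CC[C@]2(C)O[Si](CC)(CC)CC | intermediate (not isolated)
18 | C13 primary alcohol; rings C and D with C14, C18, C19, C23 as in the target, C19–OSiEt3 | CC1=CC[C@H]2[C@@H]([C@@H]1CO)C(C)(C)CC[C@]2(C)O[Si](CC)(CC)CC | intermediate
19 | C13 iodide corresponding to 18 | CC1=CC[C@H]2[C@@H]([C@@H]1CI)C(C)(C)CC[C@]2(C)O[Si](CC)(CC)CC | intermediate
20 | C13 triphenylphosphonium iodide corresponding to 18 | CC1=CC[C@H]2[C@@H]([C@@H]1C[P+](c1ccccc1)(c1ccccc1)c1ccccc1)C(C)(C)CC[C@]2(C)O[Si](CC)(CC)CC.[I-] | intermediate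
21 | (2E,6E)-3,7,11-trimethyldodeca-2,6,10-trien-1-yl acetate (farnesyl acetate) | CC(=O)OC/C=C(\C)CC/C=C(\C)CCC=C(C)C | starting material
22 | (2E,6S,7S,10S)-6,7:10,11-diepoxy-3,7,11-trimethyldodec-2-en-1-yl acetate | CC(=O)OC/C=C(\C)CC[C@@H]1O[C@@]1(C)CC[C@@H]1OC1(C)C | intermediate
23 | 2-methyl-1,3-dioxan-2-ylium triflate trans-fused to ring B through C10–O and C11–C12–O; rings A and B formed, C3–OSiMe3 | C1[C@H]2[C@]3(C)CC[C@H](O[Si](C)(C)C)C(C)(C)O[C@H]3CC[C@]2(C)[O+]=C(C)O1.[O-]S(=O)(=O)C(F)(F)F | intermediate (not isolated)
24 | C12 acetate, C10 tertiary alcohol, C3 trimethylsilyl ether of the ring A/B bicycle | CC(=O)OC[C@H]1[C@]2(C)CC[C@H](O[Si](C)(C)C)C(C)(C)O[C@H]2CC[C@]1(C)O | intermediate (not isolated)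
25 | ring A/B triol: trans-fused oxepane–cyclohexane with C3–OH, C10(Me)–OH and C11–CH2OH, all centres as in the target | OC[C@H]1[C@]2(C)CC[C@H](O)C(C)(C)O[C@H]2CC[C@]1(C)O | intermediate
26 | tris(triethylsilyl) ether of 25 | CC[Si](CC)(CC)OC[C@H]1[C@]2(C)CC[C@H](O[Si](CC)(CC)CC)C(C)(C)O[C@H]2CC[C@]1(C)O[Si](CC)(CC)CC | intermediate
27 | C12 aldehyde with C3 and C10 triethylsilyl ethers | O=C[C@H]1[C@]2(C)CC[C@H](O[Si](CC)(CC)CC)C(C)(C)O[C@H]2CC[C@]1(C)O[Si](CC)(CC)CC | intermediate
28 | C13 triphenylphosphonium ylide from 20 | CC1=CC[C@H]2[C@@H]([C@@H]1C=P(c1ccccc1)(c1ccccc1)c1ccccc1)C(C)(C)CC[C@]2(C)O[Si](CC)(CC)CC | intermediate (not isolated)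
29 | 3,10,19-tris(triethylsilyl) ether of the (12Z)-12,13-didehydro derivative of the target | CC1=CC[C@H]2[C@@H]([C@@H]1/C=C\[C@H]1[C@]3(C)CC[C@H](O[Si](CC)(CC)CC)C(C)(C)O[C@H]3CC[C@]1(C)O[Si](CC)(CC)CC)C(C)(C)CC[C@]2(C)O[Si](CC)(CC)CC | intermediate
30 | 3,10,19-tris(triethylsilyl) ether of the target | CC1=CC[C@H]2[C@@H]([C@@H]1CC[C@H]1[C@]3(C)CC[C@H](O[Si](CC)(CC)CC)C(C)(C)O[C@H]3CC[C@]1(C)O[Si](CC)(CC)CC)C(C)(C)CC[C@]2(C)O[Si](CC)(CC)CC | intermediate
31 | target; 3S,6S,7S,10S,11S,14S,18S,19S,23R in the numbering used here | CC1=CC[C@H]2[C@@H]([C@@H]1CC[C@H]1[C@]3(C)CC[C@H](O)C(C)(C)O[C@H]3CC[C@]1(C)O)C(C)(C)CC[C@]2(C)O | target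

**Step count and risks**

Total: 22 steps. Longest linear sequence: 18 steps (steps 1–15, then 20–22); the left half takes 4 steps (16–19).

Steps most likely to fail:

1. Step 17. The alkene that carries the allylic acetate may be too weak a nucleophile to open the epoxonium ion, or the C10 cation may lose a proton before the ester closes onto it. The fallback sets out from 22 and returns at 25. The acetate is removed (K2CO3, MeOH) to give the diepoxy farnesol F1, which is silylated (t-BuMe2SiCl, imidazole, DMF) to the silyl ether F2, whose alkene is no longer deactivated by an ester. The Me3SiOTf/2,6-di-tert-butyl-4-methylpyridine treatment is then used in its established form, a tandem oxa-/carbacyclisation that ends in proton loss, and should give the ring B exo-methylene bicycle F3 together with its C9=C10 isomer F4, both as C3 trimethylsilyl ethers. Mukaiyama hydration (Mn(dpm)3 with dpm = 2,2,6,6-tetramethylheptane-3,5-dionate, PhSiH3, O2, i-PrOH; then P(OEt)3) takes both alkenes through the same tertiary C10 radical, which O2 should trap on the equatorial side away from the axial C6 methyl, to the tertiary alcohol F5. Bu4NF then removes both silyl groups and gives 25.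

2. Step 7. The shift may run through the non-chelated, dipole-opposed conformer of the ketol, which would give the C19 epimer; a shift of the methylene C21 is the second concern. The fallback sets out from 5 and returns at 11. 1-Ethoxyvinyllithium (ethyl vinyl ether, t-BuLi, THF, −78 °C) adds to the C20 ketone from the convex face to give the enol ether carbinol F6, and dilute HCl unmasks the C20-epimeric ketol F7 (acetyl convex, hydroxyl concave). As its potassium alkoxide (KOt-Bu, THF, 0 °C) F7 has no chelate and rearranges through the dipole-opposed conformer. With both the carbinol configuration and the conformer reversed, the same shift of C18 delivers 11.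

3. Step 1. Cycloaddition at the enone carbon next to the quaternary centre may be so slow that turnover is poor and the catalyst no longer controls the face. The fallback sets out from 1 and returns at 3. α-Iodination (I2, pyridine, CH2Cl2) gives the iodoenone F8, and carbonylation (PdCl2(PPh3)2, CO, MeOH, Et3N) gives the keto ester F9, a much more reactive dienophile that binds a chiral Lewis acid through both carbonyl groups. Its cycloaddition with isoprene under Cu(OTf)2 and (S,S)-2,2′-(propane-2,2-diyl)bis(4-tert-butyl-4,5-dihydrooxazole), the ligand enantiomer being chosen for the required face, gives the angular ester F10. Krapcho dealkoxycarbonylation (LiCl, wet DMSO, 140 °C), with protonation to the more stable cis ring fusion, gives 3; the C23 centre set in the cycloaddition carries the absolute configuration.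

**Further compounds**

F1 | step 17 | (2E,6S,7S,10S)-6,7:10,11-diepoxy-3,7,11-trimethyldodec-2-en-1-ol | OC/C=C(\C)CC[C@@H]1O[C@@]1(C)CC[C@@H]1OC1(C)C
F2 | step 17 | tert-butyldimethylsilyl ether of F1 | CC(C)(C)[Si](C)(C)OC/C=C(\C)CC[C@@H]1O[C@@]1(C)CC[C@@H]1OC1(C)C
F3 | step 17 | ring A/B bicycle with exocyclic C10 methylene, C12–OSi(t-Bu)Me2 and C3–OSiMe3 | CC(C)(C)[Si](C)(C)OC[C@H]1[C@]2(C)CC[C@H](O[Si](C)(C)C)C(C)(C)O[C@H]2CCC1=C
F4 | step 17 | C9=C10 alkene isomer of F3 | CC(C)(C)[Si](C)(C)OC[C@H]1[C@]2(C)CC[C@H](O[Si](C)(C)C)C(C)(C)O[C@H]2CC=C1C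
F5 | step 17 | C10 tertiary alcohol with C12–OSi(t-Bu)Me2 and C3–OSiMe3 | CC(C)(C)[Si](C)(C)OC[C@H]1[C@]2(C)CC[C@H](O[Si](C)(C)C)C(C)(C)O[C@H]2CC[C@]1(C)O
F6 | step 7 | 1-(1-ethoxyvinyl) C20 carbinol from 5; hydroxyl on the concave face | CC1=CC[C@H]2[C@@H](C1=O)C(C)(C)C[C@]2(O)C(=C)OCC
F7 | step 7 | C20 epimer of ketol 10; acetyl convex, hydroxyl concave | CC1=CC[C@H]2[C@@H](C1=O)C(C)(C)C[C@]2(O)C(C)=O
F8 | step 1 | 2-iodo-4,4-dimethylcyclopent-2-en-1-one | CC1(C)CC(=O)C(I)=C1
F9 | step 1 | methyl 3,3-dimethyl-5-oxocyclopent-1-ene-1-carboxylate | COC(=O)C1=CC(C)(C)CC1=O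
F10 | step 1 | methyl 3,3,5-trimethyl-1-oxo-1,2,3,3a,4,7-hexahydro-7aH-indene-7a-carboxylate; cis-fused, ester in place of H18 | CC1=CC[C@@]2(C(=O)OC)[C@@H](C1)C(C)(C)CC2=O
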